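**Retrosynthetic overview**

1. The target is ent-epicatechin-(4β→8)-epicatechin-4β-ol. Endgame: hydrogenolysis of nine benzyl ethers ⇐ fluoride removal of two silyl ethers ⇐ face-selective ionic reduction of a tertiary C4 carbinol, which sets the all-cis upper unit.
2. Key disconnection, two bonds in one flask: lower-unit O1–C8a (closes lower ring C) and lower C8–upper C4. A C8≡C8a aryne in lower ring A, released from an ortho bromine/fluorine pair, is captured by the tethered C2 alkoxide; the C8 aryllithium so formed adds to the upper-unit 4-ketone.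
3. Enabling feature: in lower ring A the ether carbon C8a and the interflavan carbon C8 are neighbours, and C8 is flanked on its other side by oxygenated C7. These two ortho bonds are the two ends of one aryne, and both the six-membered tether (O1–C2–C3–C4–C4a–C8a) and the C7 oxygen send oxygen to C8a and the carbanion to C8.
4. Key-step partners: an acyclic syn,syn-triol chain (C3/C4 by glycolate syn-aldol, C2 by chelation-controlled aryl Grignard addition) built on a formylated, brominated 5-fluororesorcinol dibenzyl ether; and a 4-ketone made from (+)-epicatechin by benzylation, silylation and C4 oxidation.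
5. Ring order: lower ring A and the three upper rings are bought; lower ring B arrives with the Grignard reagent; lower ring C is the only ring made and is closed last, in the key step.

Key step: step 14

Remark: the target is read as upper unit (2S,3S,4R), all-cis, and lower unit (2R,3R,4S), 2,3-cis-3,4-trans; (+)-epicatechin [(2S,3S)] and 5-fluorobenzene-1,3-diol are taken as purchasable.

**Route**

Step 1
Reactants: 1 5-fluorobenzene-1,3-diol
Product: 2 1,3-bis(benzyloxy)-5-fluorobenzene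
Conditions: BnBr (2.2 equiv), K2CO3, DMF, rt
Reagents that add atoms: benzyl bromide BrCc1ccccc1
Why: Williamson ether synthesis on both phenols gives benzyl ethers that survive every organometallic step and leave by hydrogenolysis at the end.

Step 2
Reactants: 2 1,3-bis(benzyloxy)-5-fluorobenzene
Product: 4 2,4-bis(benzyloxy)-6-fluorobenzaldehyde, via iminium salt 3 (not isolated)
Conditions: POCl3, DMF, 0 → 60 °C; aq. NaOAc
Reagents that add atoms: N,N-dimethylformamide CN(C)C=O; water O
Why: Vilsmeier–Haack formylation should go para to one benzyloxy group and ortho to fluorine (two equivalent sites), the site between the two benzyloxy groups being more hindered.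

Step 3
Reactants: 4 2,4-bis(benzyloxy)-6-fluorobenzaldehyde
Product: 5 4,6-bis(benzyloxy)-3-bromo-2-fluorobenzaldehyde
Conditions: NBS (1.05 equiv), MeCN, 0 °C → rt, dark
Reagents that add atoms: N-bromosuccinimide O=C1CCC(=O)N1Br
Why: electrophilic aromatic bromination should take the remaining position para to a benzyloxy group (between fluorine and benzyloxy), as in the 5-bromination of 2,4-dialkoxybenzaldehydes, which installs the ortho bromine/fluorine pair that later releases the aryne.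

Step 4
Reactants: 6 (R)-4-benzyloxazolidin-2-one; 7 (benzyloxy)acetyl chloride
Product: 8 (R)-4-benzyl-3-[(benzyloxy)acetyl]oxazolidin-2-one
Conditions: n-BuLi, THF, −78 °C; then 7, −78 → 0 °C
Reagents that add atoms: none
Why: N-acylation of the lithiated oxazolidinone gives the glycolate imide needed for the auxiliary-controlled aldol reaction.

Step 5
Reactants: 8 (R)-4-benzyl-3-[(benzyloxy)acetyl]oxazolidin-2-one; 5 4,6-bis(benzyloxy)-3-bromo-2-fluorobenzaldehyde
Product: 10 (R)-4-benzyl-3-[(2R,3S)-2-(benzyloxy)-3-[4,6-bis(benzyloxy)-3-bromo-2-fluorophenyl]-3-hydroxypropanoyl]oxazolidin-2-one, via boron enolate 9 (not isolated)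
Conditions: n-Bu2BOTf, Et3N, CH2Cl2, −78 → 0 °C; then 5, −78 → 0 °C; pH 7 buffer, MeOH, H2O2, 0 °C
Reagents that add atoms: none
Why: Evans boron glycolate syn-aldol reaction, in which the Z-enolate reacts through a chair Zimmerman–Traxler transition state on the face remote from the auxiliary benzyl group, should set the 2R,3S syn pair that becomes C3 and C4 of the lower unit.

Step 6
Reactants: 10 aldol adduct
Product: 11 (R)-4-benzyl-3-[(2R,3S)-2-(benzyloxy)-3-[4,6-bis(benzyloxy)-3-bromo-2-fluorophenyl]-3-[(tert-butyldimethylsilyl)oxy]propanoyl]oxazolidin-2-one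
Conditions: TBSOTf, 2,6-lutidine, CH2Cl2, −78 → 0 °C
Reagents that add atoms: tert-butyldimethylsilyl triflate CC(C)(C)[Si](C)(C)OS(=O)(=O)C(F)(F)F
Why: silylation of the hindered, ionisable benzylic alcohol with a silyl triflate under non-acidic conditions blocks retro-aldol cleavage and gives a bulky, weakly basic ether at the future C4.

Step 7
Reactants: 11 silylated imide
Product: 12 (2S,3S)-2-(benzyloxy)-3-[4,6-bis(benzyloxy)-3-bromo-2-fluorophenyl]-3-[(tert-butyldimethylsilyl)oxy]propan-1-ol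
Conditions: LiBH4, MeOH (2 equiv), THF, 0 °C
Reagents that add atoms: none
Why: reductive cleavage of the N-acyloxazolidinone by LiBH4 gives the primary alcohol and returns the auxiliary, while aryl halides, ethers and both stereocentres are untouched.

Step 8
Reactants: 12 primary alcohol
Product: 13 (2R,3S)-2-(benzyloxy)-3-[4,6-bis(benzyloxy)-3-bromo-2-fluorophenyl]-3-[(tert-butyldimethylsilyl)oxy]propanal
Conditions: Dess–Martin periodinane, NaHCO3, CH2Cl2, 0 °C → rt
Reagents that add atoms: none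
Why: buffered Dess–Martin oxidation should give the α-benzyloxy aldehyde without epimerisation or β-elimination.

Step 9
Reactants: 13 aldehyde; 14 1,2-bis(benzyloxy)-4-bromobenzene
Product: 16 (1R,2S,3S)-2-(benzyloxy)-1-[3,4-bis(benzyloxy)phenyl]-3-[4,6-bis(benzyloxy)-3-bromo-2-fluorophenyl]-3-[(tert-butyldimethylsilyl)oxy]propan-1-ol, via Grignard reagent 15 (not isolated)
Conditions: 14, Mg, THF, rt; then 13, MgBr2·OEt2, CH2Cl2, −78 °C; aq. NH4Cl
Reagents that add atoms: none
Why: chelation-controlled Grignard addition (Cram chelate model), with magnesium bridging the aldehyde oxygen and the α-benzyloxy group and the aryl group adding from the side of the α-hydrogen, should give the 1,2-syn alcohol (C2 of the lower unit, R) with its hydroxyl free for the ring closure.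

Step 10
Reactants: 17 (+)-epicatechin
Product: 18 (2S,3S)-5,7-bis(benzyloxy)-2-[3,4-bis(benzyloxy)phenyl]chroman-3-ol
Conditions: BnBr (4.2 equiv), K2CO3, DMF, 0 °C → rt
Reagents that add atoms: benzyl bromide BrCc1ccccc1
Why: Williamson benzylation takes the four phenols, which are far more acidic than the secondary 3-hydroxyl.

Step 11
Reactants: 18 tetra-O-benzyl-(+)-epicatechin
Product: 19 tert-butyl{[(2S,3S)-5,7-bis(benzyloxy)-2-[3,4-bis(benzyloxy)phenyl]chroman-3-yl]oxy}dimethylsilane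
Conditions: TBSCl, imidazole, DMF, rt
Reagents that add atoms: tert-butyldimethylsilyl chloride CC(C)(C)[Si](C)(C)Cl
Why: silylation of the 3-hydroxyl gives a base-stable, bulky ether that later shields one face of C4.

Step 12
Reactants: 19 3-O-silyl ether
Product: 20 (2S,3S,4R)-5,7-bis(benzyloxy)-2-[3,4-bis(benzyloxy)phenyl]-3-[(tert-butyldimethylsilyl)oxy]chroman-4-ol
Conditions: DDQ (2 equiv), CH2Cl2/H2O, rt
Reagents that add atoms: water O
Why: DDQ benzylic oxidation by hydride abstraction from C4 gives a cation stabilised by the 5,7-dioxygenated ring A, which water should capture trans to the 3-silyloxy group (this centre is removed in step 13).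

Step 13
Reactants: 20 4-alcohol
Product: 21 (2S,3R)-5,7-bis(benzyloxy)-2-[3,4-bis(benzyloxy)phenyl]-3-[(tert-butyldimethylsilyl)oxy]chroman-4-one
Conditions: Dess–Martin periodinane, NaHCO3, CH2Cl2, rt
Reagents that add atoms: none
Why: Dess–Martin oxidation of the benzylic alcohol under neutral conditions should give the 2,3-cis 4-ketone without epimerising C2 or C3.

Step 14
Reactants: 16 acyclic bromofluoroaryl alcohol; 21 upper-unit 4-ketone
Product: 25 (2S,3R,4R)-5,7-bis(benzyloxy)-2-[3,4-bis(benzyloxy)phenyl]-3-[(tert-butyldimethylsilyl)oxy]-4-{(2R,3S,4S)-3,5,7-tris(benzyloxy)-2-[3,4-bis(benzyloxy)phenyl]-4-[(tert-butyldimethylsilyl)oxy]chroman-8-yl}chroman-4-ol, via aryllithium alkoxide 22 (not isolated), via aryne alkoxide 23 (not isolated), via 8-lithioflavan 24 (not isolated)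
Conditions: MeLi (1.0 equiv), THF, −78 °C; t-BuLi (2.0 equiv), −78 °C, then −30 °C; recool to −78 °C, 21 (0.9 equiv), THF, −78 → −50 °C; AcOH
Reagents that add atoms: none
Why: Proposed new method: MeLi forms the C2 lithium alkoxide and t-BuLi exchanges the C8 bromine, the 2-fluoroaryllithium 22 loses LiF on warming to the C8≡C8a aryne 23, the tethered alkoxide adds to C8a (forming O1–C8a and ring C) and the C8 aryllithium 24 thus created adds to the C4 carbonyl of 21, so that ring closure and interflavan C–C bond formation share one carbanion. The closest known reaction types are the aryne ring closure of halogenoaryl-propanolates to chromans, aryne cyclisation–electrophile trapping sequences of heteroatom-tethered haloarenes, and the addition of 8-lithioflavans made from 8-bromides to 3-silyloxyflavan-4-ones; only their merger in one flask is new. Ring C closes in 6-exo-dig mode by attack of oxygen on the in-plane aryne orbital, and no lower-unit stereocentre is touched because the C2–O bond is not broken, so the 2,3-cis-3,4-trans pattern is carried over unchanged from the syn,syn chain. The new carbinol centre should form by attack anti to the pseudo-axial 3-silyloxy group of 21, but its configuration is immaterial because it is planarised in step 15. Regioselectivity is needed at the aryne and is secured threefold: the bromine/fluorine pair fixes the aryne between C8 and C8a, the six-membered tether can only deliver oxygen to C8a, and the inductive effect of the C7 benzyloxy group places the negative charge on C8. Chemoselectivity (carbonyl addition before proton transfer or enolisation) rests on the absence of any N–H or O–H acid after ring closure, on the destruction of t-BuBr by the second equivalent of t-BuLi, and on the low temperature of the ketone addition.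

Step 15
Reactants: 25 tertiary carbinol (used without prolonged storage)
Product: 26 tert-butyl{[(2S,3S,4R)-5,7-bis(benzyloxy)-2-[3,4-bis(benzyloxy)phenyl]-4-{(2R,3S,4S)-3,5,7-tris(benzyloxy)-2-[3,4-bis(benzyloxy)phenyl]-4-[(tert-butyldimethylsilyl)oxy]chroman-8-yl}chroman-3-yl]oxy}dimethylsilane
Conditions: n-Bu3SnH (5 equiv), CF3CO2H (2 equiv), CH2Cl2, −40 → 0 °C
Reagents that add atoms: none
Why: ionic hydrogenation of the doubly benzylic tertiary alcohol should deliver hydride to the planar C4 cation from the face anti to the pseudo-axial 3-silyloxy group and the C2 aryl group, leaving the lower unit cis to both (4R, all-cis), while the far less ionisable secondary C4 silyl ether of the lower unit should stay intact.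

Step 16
Reactants: 26 bis-silyl ether
Product: 27 (2R,3R,4S)-3,5,7-tris(benzyloxy)-2-[3,4-bis(benzyloxy)phenyl]-8-{(2S,3S,4R)-5,7-bis(benzyloxy)-2-[3,4-bis(benzyloxy)phenyl]-3-hydroxychroman-4-yl}chroman-4-ol
Conditions: Bu4NF, AcOH, THF, 0 → 40 °C
Reagents that add atoms: none
Why: fluoride-induced desilylation buffered with acetic acid should free the upper 3-hydroxyl and the lower 4-hydroxyl without acid- or base-induced reaction at the benzylic C4 centre.

Step 17
Reactants: 27 nona-O-benzyl diol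
Product: 28 (2R,3R,4S)-2-(3,4-dihydroxyphenyl)-8-[(2S,3S,4R)-2-(3,4-dihydroxyphenyl)-3,5,7-trihydroxychroman-4-yl]chromane-3,4,5,7-tetrol
Conditions: H2 (1 atm), Pd(OH)2/C, THF/MeOH/H2O, rt, short reaction time
Reagents that add atoms: none
Why: catalytic hydrogenolysis removes the eight aryl benzyl ethers and the 3-O-benzyl ether under neutral conditions, under which the benzylic C4 hydroxyl and the interflavan bond should persist.

**Compound list**

1 | 5-fluorobenzene-1,3-diol | Oc1cc(O)cc(F)c1 | starting material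
2 | 1,3-bis(benzyloxy)-5-fluorobenzene | Fc1cc(OCc2ccccc2)cc(OCc2ccccc2)c1 | intermediate
3 | [2,4-bis(benzyloxy)-6-fluorophenyl]methylidene(dimethyl)iminium chloride | C[N+](C)=Cc1c(F)cc(OCc2ccccc2)cc1OCc1ccccc1.[Cl-] | intermediate
4 | 2,4-bis(benzyloxy)-6-fluorobenzaldehyde | O=Cc1c(F)cc(OCc2ccccc2)cc1OCc1ccccc1 | intermediate
5 | 4,6-bis(benzyloxy)-3-bromo-2-fluorobenzaldehyde | O=Cc1c(F)c(Br)c(OCc2ccccc2)cc1OCc1ccccc1 | intermediate
6 | (R)-4-benzyloxazolidin-2-one | O=C1N[C@H](Cc2ccccc2)CO1 | starting material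
7 | (benzyloxy)acetyl chloride | O=C(Cl)COCc1ccccc1 | starting material
8 | (R)-4-benzyl-3-[(benzyloxy)acetyl]oxazolidin-2-one | O=C(COCc1ccccc1)N1C(=O)OC[C@H]1Cc1ccccc1 | intermediate
9 | (R)-4-benzyl-3-[(Z)-2-(benzyloxy)-1-[(dibutylboranyl)oxy]ethenyl]oxazolidin-2-one (boron enolate) | CCCCB(CCCC)O/C(=C\OCc1ccccc1)N1C(=O)OC[C@H]1Cc1ccccc1 | intermediate
10 | (R)-4-benzyl-3-[(2R,3S)-2-(benzyloxy)-3-[4,6-bis(benzyloxy)-3-bromo-2-fluorophenyl]-3-hydroxypropanoyl]oxazolidin-2-one | O=C([C@H](OCc1ccccc1)[C@H](c1c(F)c(Br)c(OCc2ccccc2)cc1OCc1ccccc1)O)N1C(=O)OC[C@H]1Cc1ccccc1 | intermediate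
11 | (R)-4-benzyl-3-[(2R,3S)-2-(benzyloxy)-3-[4,6-bis(benzyloxy)-3-bromo-2-fluorophenyl]-3-[(tert-butyldimethylsilyl)oxy]propanoyl]oxazolidin-2-one | O=C([C@H](OCc1ccccc1)[C@H](c1c(F)c(Br)c(OCc2ccccc2)cc1OCc1ccccc1)O[Si](C)(C)C(C)(C)C)N1C(=O)OC[C@H]1Cc1ccccc1 | intermediate
12 | (2S,3S)-2-(benzyloxy)-3-[4,6-bis(benzyloxy)-3-bromo-2-fluorophenyl]-3-[(tert-butyldimethylsilyl)oxy]propan-1-ol | OC[C@H](OCc1ccccc1)[C@H](c1c(F)c(Br)c(OCc2ccccc2)cc1OCc1ccccc1)O[Si](C)(C)C(C)(C)C | intermediate
13 | (2R,3S)-2-(benzyloxy)-3-[4,6-bis(benzyloxy)-3-bromo-2-fluorophenyl]-3-[(tert-butyldimethylsilyl)oxy]propanal | O=C[C@H](OCc1ccccc1)[C@H](c1c(F)c(Br)c(OCc2ccccc2)cc1OCc1ccccc1)O[Si](C)(C)C(C)(C)C | intermediate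
14 | 1,2-bis(benzyloxy)-4-bromobenzene | Brc1ccc(OCc2ccccc2)c(OCc2ccccc2)c1 | starting material
15 | [3,4-bis(benzyloxy)phenyl]magnesium bromide | Br[Mg]c1ccc(OCc2ccccc2)c(OCc2ccccc2)c1 | intermediate
16 | (1R,2S,3S)-2-(benzyloxy)-1-[3,4-bis(benzyloxy)phenyl]-3-[4,6-bis(benzyloxy)-3-bromo-2-fluorophenyl]-3-[(tert-butyldimethylsilyl)oxy]propan-1-ol (syn,syn chain) | O[C@H](c1ccc(OCc2ccccc2)c(OCc2ccccc2)c1)[C@H](OCc1ccccc1)[C@H](c1c(F)c(Br)c(OCc2ccccc2)cc1OCc1ccccc1)O[Si](C)(C)C(C)(C)C | intermediate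
17 | (+)-epicatechin, (2S,3S)-2-(3,4-dihydroxyphenyl)chromane-3,5,7-triol | Oc1cc(O)c2c(c1)O[C@@H](c1ccc(O)c(O)c1)[C@@H](O)C2 | starting material
18 | (2S,3S)-5,7-bis(benzyloxy)-2-[3,4-bis(benzyloxy)phenyl]chroman-3-ol | C(c1ccccc1)Oc1cc(OCc3ccccc3)c2c(c1)O[C@@H](c1ccc(OCc3ccccc3)c(OCc3ccccc3)c1)[C@@H](O)C2 | intermediate
19 | tert-butyl{[(2S,3S)-5,7-bis(benzyloxy)-2-[3,4-bis(benzyloxy)phenyl]chroman-3-yl]oxy}dimethylsilane | C(c1ccccc1)Oc1cc(OCc3ccccc3)c2c(c1)O[C@@H](c1ccc(OCc3ccccc3)c(OCc3ccccc3)c1)[C@@H](O[Si](C)(C)C(C)(C)C)C2 | intermediate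
20 | (2S,3S,4R)-5,7-bis(benzyloxy)-2-[3,4-bis(benzyloxy)phenyl]-3-[(tert-butyldimethylsilyl)oxy]chroman-4-ol (4-OH trans to 3-O) | C(c1ccccc1)Oc1cc(OCc3ccccc3)c2c(c1)O[C@@H](c1ccc(OCc3ccccc3)c(OCc3ccccc3)c1)[C@@H](O[Si](C)(C)C(C)(C)C)[C@@H]2O | intermediate
21 | (2S,3R)-5,7-bis(benzyloxy)-2-[3,4-bis(benzyloxy)phenyl]-3-[(tert-butyldimethylsilyl)oxy]chroman-4-one (2,3-cis) | C(c1ccccc1)Oc1cc(OCc3ccccc3)c2c(c1)O[C@@H](c1ccc(OCc3ccccc3)c(OCc3ccccc3)c1)[C@@H](O[Si](C)(C)C(C)(C)C)C2=O | intermediate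
22 | lithium alkoxide of 16 with lithium in place of bromine (2-fluoroaryllithium) | [Li]O[C@H](c1ccc(OCc2ccccc2)c(OCc2ccccc2)c1)[C@H](OCc1ccccc1)[C@H](c1c(F)c([Li])c(OCc2ccccc2)cc1OCc1ccccc1)O[Si](C)(C)C(C)(C)C | intermediate
23 | aryne lithium alkoxide (3,5-bis(benzyloxy)benzyne ring carrying the chain) | [Li]O[C@H](c1ccc(OCc2ccccc2)c(OCc2ccccc2)c1)[C@H](OCc1ccccc1)[C@H](C1=C(OCc2ccccc2)C=C(OCc2ccccc2)C#C1)O[Si](C)(C)C(C)(C)C | intermediate
24 | [(2R,3S,4S)-3,5,7-tris(benzyloxy)-2-[3,4-bis(benzyloxy)phenyl]-4-[(tert-butyldimethylsilyl)oxy]chroman-8-yl]lithium | [Li]c1c(OCc2ccccc2)cc(OCc2ccccc2)c2c1O[C@H](c1ccc(OCc3ccccc3)c(OCc3ccccc3)c1)[C@H](OCc1ccccc1)[C@H]2O[Si](C)(C)C(C)(C)C | intermediate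
25 | (2S,3R,4R)-5,7-bis(benzyloxy)-2-[3,4-bis(benzyloxy)phenyl]-3-[(tert-butyldimethylsilyl)oxy]-4-{(2R,3S,4S)-3,5,7-tris(benzyloxy)-2-[3,4-bis(benzyloxy)phenyl]-4-[(tert-butyldimethylsilyl)oxy]chroman-8-yl}chroman-4-ol (expected C4 epimer) | C(c1ccccc1)Oc1cc(OCc3ccccc3)c2c(c1)O[C@@H](c1ccc(OCc3ccccc3)c(OCc3ccccc3)c1)[C@@H](O[Si](C)(C)C(C)(C)C)[C@]2(O)c1c(OCc2ccccc2)cc(OCc2ccccc2)c2c1O[C@H](c1ccc(OCc3ccccc3)c(OCc3ccccc3)c1)[C@H](OCc1ccccc1)[C@H]2O[Si](C)(C)C(C)(C)C | intermediate
26 | tert-butyl{[(2S,3S,4R)-5,7-bis(benzyloxy)-2-[3,4-bis(benzyloxy)phenyl]-4-{(2R,3S,4S)-3,5,7-tris(benzyloxy)-2-[3,4-bis(benzyloxy)phenyl]-4-[(tert-butyldimethylsilyl)oxy]chroman-8-yl}chroman-3-yl]oxy}dimethylsilane (upper unit all-cis) | C(c1ccccc1)Oc1cc(OCc3ccccc3)c2c(c1)O[C@@H](c1ccc(OCc3ccccc3)c(OCc3ccccc3)c1)[C@@H](O[Si](C)(C)C(C)(C)C)[C@H]2c1c(OCc2ccccc2)cc(OCc2ccccc2)c2c1O[C@H](c1ccc(OCc3ccccc3)c(OCc3ccccc3)c1)[C@H](OCc1ccccc1)[C@H]2O[Si](C)(C)C(C)(C)C | intermediate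
27 | (2R,3R,4S)-3,5,7-tris(benzyloxy)-2-[3,4-bis(benzyloxy)phenyl]-8-{(2S,3S,4R)-5,7-bis(benzyloxy)-2-[3,4-bis(benzyloxy)phenyl]-3-hydroxychroman-4-yl}chroman-4-ol | C(c1ccccc1)Oc1cc(OCc3ccccc3)c2c(c1)O[C@@H](c1ccc(OCc3ccccc3)c(OCc3ccccc3)c1)[C@@H](O)[C@H]2c1c(OCc2ccccc2)cc(OCc2ccccc2)c2c1O[C@H](c1ccc(OCc3ccccc3)c(OCc3ccccc3)c1)[C@H](OCc1ccccc1)[C@H]2O | intermediate
28 | (2R,3R,4S)-2-(3,4-dihydroxyphenyl)-8-[(2S,3S,4R)-2-(3,4-dihydroxyphenyl)-3,5,7-trihydroxychroman-4-yl]chromane-3,4,5,7-tetrol | Oc1cc(O)c2c(c1)O[C@@H](c1ccc(O)c(O)c1)[C@@H](O)[C@H]2c1c(O)cc(O)c2c1O[C@H](c1ccc(O)c(O)c1)[C@H](O)[C@H]2O | target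

**Summary and risks**

Total step count: 17. Longest linear sequence: 12 steps (steps 1, 2, 3, 5, 6, 7, 8, 9, 14, 15, 16, 17).

Steps most likely to fail:

Step 14 (proposed new method). The relay may break between ring closure and carbonyl addition. The crowded C8 lithium species may be protonated, or may remove the C3 proton of ketone 21 instead of adding to it, which would lead to enolisation, C3 epimerisation or retro-oxa-Michael ring opening. Fallback with known chemistry, setting out from 16: the aryne ring closure is run alone (MeLi, then t-BuLi, THF, −78 → −30 °C, MeOH quench) to give (2R,3S,4S)-3,5,7-tris(benzyloxy)-2-[3,4-bis(benzyloxy)phenyl]-4-[(tert-butyldimethylsilyl)oxy]chroman F1. Regioselective electrophilic bromination at C8 (NBS, CH2Cl2, −40 °C) gives the 8-bromoflavan F2. Bromine–lithium exchange (t-BuLi, THF, −78 °C), transmetalation with anhydrous CeCl3 to suppress enolisation, and addition to 21 return to the route at 25.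

Step 15. Competitive acid ionisation of the lower-unit C4–O silyl ether (loss or scrambling of the 4-oxygen) or elimination from the upper C4 cation may accompany the reduction. Fallback, setting out from 25: the tertiary alcohol is activated without Brønsted acid by acylation (trifluoroacetic anhydride, 2,6-di-tert-butyl-4-methylpyridine, CH2Cl2, −78 °C) to the tertiary trifluoroacetate F3. This should ionise on warming to −40 °C in the buffered solution and be captured by n-Bu3SnH from the same face, returning to the route at 26.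

Step 17. Hydrogenolytic cleavage of the free benzylic C4–OH bond of the lower unit (over-reduction to the 4-deoxy dimer) may compete with debenzylation. Fallback, setting out from 26: the deprotection order is reversed, so that the bulky silyl ether guards the C4–O bond during hydrogenation. Hydrogenolysis of 26 (H2, Pd(OH)2/C, THF/MeOH) gives the bis-silyl ether of the target F4, and buffered fluoride (Bu4NF, AcOH, THF, under argon) then removes both silyl groups and returns to the route at 28.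

Further compounds
F1 | step 14 | (2R,3S,4S)-3,5,7-tris(benzyloxy)-2-[3,4-bis(benzyloxy)phenyl]-4-[(tert-butyldimethylsilyl)oxy]chroman | c1c(OCc2ccccc2)cc(OCc2ccccc2)c2c1O[C@H](c1ccc(OCc3ccccc3)c(OCc3ccccc3)c1)[C@H](OCc1ccccc1)[C@H]2O[Si](C)(C)C(C)(C)C
F2 | step 14 | (2R,3S,4S)-3,5,7-tris(benzyloxy)-2-[3,4-bis(benzyloxy)phenyl]-8-bromo-4-[(tert-butyldimethylsilyl)oxy]chroman | Brc1c(OCc2ccccc2)cc(OCc2ccccc2)c2c1O[C@H](c1ccc(OCc3ccccc3)c(OCc3ccccc3)c1)[C@H](OCc1ccccc1)[C@H]2O[Si](C)(C)C(C)(C)C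
F3 | step 15 | C4 trifluoroacetate of 25 | C(c1ccccc1)Oc1cc(OCc3ccccc3)c2c(c1)O[C@@H](c1ccc(OCc3ccccc3)c(OCc3ccccc3)c1)[C@@H](O[Si](C)(C)C(C)(C)C)[C@]2(OC(=O)C(F)(F)F)c1c(OCc2ccccc2)cc(OCc2ccccc2)c2c1O[C@H](c1ccc(OCc3ccccc3)c(OCc3ccccc3)c1)[C@H](OCc1ccccc1)[C@H]2O[Si](C)(C)C(C)(C)C
F4 | step 17 | bis-silyl ether of 28 (upper 3-O and lower 4-O tert-butyldimethylsilyl) | Oc1cc(O)c2c(c1)O[C@@H](c1ccc(O)c(O)c1)[C@@H](O[Si](C)(C)C(C)(C)C)[C@H]2c1c(O)cc(O)c2c1O[C@H](c1ccc(O)c(O)c1)[C@H](O)[C@H]2O[Si](C)(C)C(C)(C)C
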